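**Assumption:** the SMILES has no stereocentre and no stable stereoaxis, because the dioxepinone boat inverts freely. Mollicellin B is therefore achiral, "single enantiomer" has no consequence, and no step needs stereocontrol.

## Retrosynthetic overview
1. The last ring closed is the seven-membered lactone, formed from O6 of the chromanone ring and the ring-A CO2H.
2. Key step: the hindered diaryl ether is not cross-coupled. A retro-Smiles (O→O aryl migration) traces it back to an isomeric catechol mono-depside.
3. Ring B activates its own ipso carbon (C7) through the para chromanone C=O. Ring A supplies the ether oxygen from its own 2-OH.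
4. The depside comes from two unprotected fragments: haematommic acid, and 6,7-dihydroxy-2,2,5-trimethylchroman-4-one.
5. Ring order: pyranone (Friedel–Crafts/oxa-Michael), then ester tether, then aryl migration, then dioxepinone. No halogen, metal catalyst or protecting group is used.

## Route

**Step 1**
Reactants: 1, 2,4-dihydroxy-6-methylbenzaldehyde (o-orsellinaldehyde)
Product: 2, 6-methylbenzene-1,2,4-triol
Conditions: 30% H2O2 (1.1 equiv), NaOH (1.1 equiv), degassed H2O, 0 °C → rt, N2; HCl; Na2S2O4 wash; used crude
Reagents that add atoms: hydrogen peroxide, OO
Why: Dakin oxidation, in which hydroperoxide adds to the o,p-dihydroxy-activated aldehyde, the electron-rich aryl migrates to oxygen and the formate hydrolyses, placing the new OH between the CH3 and an existing OH.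

**Step 2**
Reactants: 2, 6-methylbenzene-1,2,4-triol; 3, 3,3-dimethylacrylic acid
Product: 4, 6,7-dihydroxy-2,2,5-trimethylchroman-4-one
Conditions: P2O5–MeSO3H (Eaton's reagent), 70 °C, 1 h, N2; ice
Reagents that add atoms: 3,3-dimethylacrylic acid (3), CC(C)=CC(=O)O
Why: One-pot Friedel–Crafts acylation/oxa-Michael chromanone annulation, where the acylium attacks C5 of the triol (para to 2-OH, ortho to 4-OH, the site favoured in benzene-1,2,4-triol and orcinol) and only the adjacent 4-OH can close the pyranone.

**Step 3**
Reactants: 5, methyl 2,4-dihydroxy-6-methylbenzoate (methyl orsellinate)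
Product: 6, methyl 3-formyl-2,4-dihydroxy-6-methylbenzoate (methyl haematommate)
Conditions: Cl2CHOMe (1.2 equiv), TiCl4 (3 equiv), CH2Cl2, −10 °C → rt; 1 M HCl; minor 5-formyl isomer removed by crystallisation
Reagents that add atoms: dichloromethyl methyl ether, COC(Cl)Cl (formyl carbon); water, O (aldehyde oxygen on hydrolytic quench)
Why: Rieche formylation, in which titanium bound to the two flanking phenoxides delivers the electrophile to C3, the most nucleophilic carbon, lying between the two OH groups.

**Step 4**
Reactants: 6, methyl haematommate
Product: 7, 3-formyl-2,4-dihydroxy-6-methylbenzoic acid (haematommic acid)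
Conditions: conc. H2SO4, 0 °C → rt, 1 h; poured onto ice; kept cold to avoid decarboxylation
Reagents that add atoms: water, O
Why: AAC1 hydrolysis of a di-ortho-substituted benzoate, in which the protonated ester ionises to a donor-stabilised acylium that water captures, while the formyl-deactivated ring resists sulfonation.

**Step 5**
Reactants: 4, 6,7-dihydroxy-2,2,5-trimethylchroman-4-one; 7, haematommic acid
Product: 8, 6-hydroxy-2,2,5-trimethyl-4-oxochroman-7-yl 3-formyl-2,4-dihydroxy-6-methylbenzoate (catechol mono-depside)
Conditions: (CF3CO)2O (3 equiv), toluene, 0 °C → rt, 3 h, 1:1 stoichiometry; aq NaHCO3 wash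
Reagents that add atoms: none
Why: Mixed-anhydride (TFAA) depside esterification, in which the hindered aroyl cation takes the less hindered 7-OH, the ring-A phenols are too H-bonded and deactivated (CHO, CO2H) to self-condense, and any 6-O-acyl isomer is carried forward because step 6 converges both.

**Step 6 (key step)**
Reactants: 8, catechol mono-depside
Product: 9, 3-formyl-4-hydroxy-2-[(6-hydroxy-2,2,5-trimethyl-4-oxochroman-7-yl)oxy]-6-methylbenzoic acid
Conditions: K2CO3 (1.0 equiv, dry powder), DMSO (0.05 M), 4 Å MS, Ar, rt → 80 °C; 1 M HCl
Reagents that add atoms: none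
Why: O→O Smiles rearrangement, in which the ring-A 2-phenoxide attacks C7 ipso through a six-membered spiro-Meisenheimer adduct stabilised by the para C4 ketone and the much less basic carboxylate leaves irreversibly; a 6-O-acyl isomer only equilibrates back to 8 by catechol acyl migration because its ipso carbon is para to the ring oxygen and unactivated, and one equivalent of carbonate leaves 6-OH protonated so ring A cannot migrate onward to O6.

**Step 7**
Reactants: 9, diaryl ether acid
Product: 10, mollicellin B
Conditions: (CF3CO)2O (5 equiv), toluene (2 mM), rt, 12 h; cold aq NaHCO3 wash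
Reagents that add atoms: none
Why: Depsidone lactonisation through the mixed trifluoroacetic anhydride/acylium, where 6-OH is the only hydroxyl within intramolecular reach, high dilution suppresses acylation of the chelated ring-A OH, and transient aryl trifluoroacetates are lost in the wash.

## Compound list
| No. | Name | SMILES | Role |
|---|---|---|---|
| 1 | 2,4-dihydroxy-6-methylbenzaldehyde | Cc1cc(O)cc(O)c1C=O | starting material |
| 2 | 6-methylbenzene-1,2,4-triol | Cc1cc(O)cc(O)c1O | intermediate |
| 3 | 3,3-dimethylacrylic acid | CC(C)=CC(=O)O | starting material |
| 4 | 6,7-dihydroxy-2,2,5-trimethylchroman-4-one | Cc1c(O)c(O)cc2OC(C)(C)CC(=O)c12 | intermediate |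
| 5 | methyl 2,4-dihydroxy-6-methylbenzoate | COC(=O)c1c(C)cc(O)cc1O | starting material |
| 6 | methyl 3-formyl-2,4-dihydroxy-6-methylbenzoate | COC(=O)c1c(C)cc(O)c(C=O)c1O | intermediate |
| 7 | 3-formyl-2,4-dihydroxy-6-methylbenzoic acid | Cc1cc(O)c(C=O)c(O)c1C(=O)O | intermediate |
| 8 | 6-hydroxy-2,2,5-trimethyl-4-oxochroman-7-yl 3-formyl-2,4-dihydroxy-6-methylbenzoate | Cc1cc(O)c(C=O)c(O)c1C(=O)Oc1cc2OC(C)(C)CC(=O)c2c(C)c1O | intermediate |
| 9 | 3-formyl-4-hydroxy-2-[(6-hydroxy-2,2,5-trimethyl-4-oxochroman-7-yl)oxy]-6-methylbenzoic acid | Cc1cc(O)c(C=O)c(Oc2cc3OC(C)(C)CC(=O)c3c(C)c2O)c1C(=O)O | intermediate |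
| 10 | mollicellin B (achiral) | Cc1cc(O)c(C=O)c2c1C(=O)Oc1c(cc3c(c1C)C(=O)CC(C)(C)O3)O2 | target |

## Summary
**Total steps:** 7.
**Longest linear sequence:** 5 steps (1→2→4→8→9→10). The ring-A branch 5→6→7→8→9→10 is also 5 steps.

**Steps most likely to fail, with fallbacks**
1. **Step 6, Smiles migration.** The nucleophile is a weak, doubly chelated phenoxide, and ring B is activated by only one ketone.
   - Fallback: reverse the polarity and change the closing bond.
   - Run SNAr of the more acidic 7-phenoxide of 4 on symmetric 2,6-difluoro-4-methylbenzaldehyde, which raises no regiochemical question.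
   - Convert the second F to OH with a hydroxide surrogate, then iodinate para to that OH.
   - Close the lactone by Pd-catalysed carbonylation (CO) onto 6-OH, making the final closure a C–C bond formation.
2. **Step 2, annulation of the air-sensitive triol.** The risks are C3 versus C5 acylation and competing tert-alkylation to a dihydrocoumarin.
   - Fallback: install the acyl group before the extra oxygen.
   - Acetylate orcinol to 2,4-dihydroxy-6-methylacetophenone.
   - Carry out Elbs persulfate hydroxylation para to the chelated 2-OH, the only free para site, to give the 2,4,5-triol.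
   - Build the pyranone by Kabbe condensation with acetone/pyrrolidine to reach 4.
3. **Step 5, protecting-group-free esterification.** The risks are self-condensation, diacylation and low conversion of the hindered acid.
   - Fallback: use a masked acyl donor.
   - Convert 7 to its acetonide, 8-formyl-7-hydroxy-2,2,5-trimethyl-4H-1,3-benzodioxin-4-one, and benzylate O7.
   - Open it with the 7-phenoxide of 4. Loss of acetone releases the Smiles-ready phenoxide directly.
   - Remove the benzyl group at the end with BCl3, assisted by the ortho formyl group.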